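**Strategy.** The oxepane (O1; C2 quaternary; C3 carbinol; C6 ethylidene carbon; C7 OCH2) is cut between its C7–O1–C2 ether unit and the four-carbon unit C3–C6, i.e. a formal (4+3) annulation. In one flask an (E)-γ-alkoxy-γ-methylallylboronate, whose alkoxy group is a MEM acetal, adds to an aldehyde that carries a vinylsilane (bond C2–C3, both stereocentres); SnCl4 then ionises the MEM ether to an oxocarbenium ion that the vinylsilane traps (bond C6–C7, E-ethylidene). The step exploits the vicinal C2(OR)–C3(OH) pair and the allylic ether O1–C7–C6=C. The vinyl group left on C2 later brings in the side chain by cross-metathesis.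

Key step: step 6

Remark: the sense of induction of the phosphoric acid in step 6 is assumed to follow the usual model for this catalyst class (the (R)-acid directs allyl groups to the Re face of aldehydes), hence the (S)-acid is written.

Step 1
Reactants: 1 tert-butyl(diphenyl)(prop-2-yn-1-yloxy)silane; 2 2-(2-bromoethyl)-1,3-dioxolane
Product: 4 tert-butyl{[5-(1,3-dioxolan-2-yl)pent-2-yn-1-yl]oxy}diphenylsilane, via lithium acetylide 3 (not isolated)
Conditions: n-BuLi, THF, −78 °C; then 2, DMPU, −78 °C → rt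
Reagents that add atoms: none
Why: SN2 alkylation of a lithium acetylide with a primary bromide in a dipolar cosolvent (acetylide alkylation), with no stereocentre formed.

Step 2
Reactants: 4 tert-butyl{[5-(1,3-dioxolan-2-yl)pent-2-yn-1-yl]oxy}diphenylsilane
Product: 5 tert-butyl{[(2E)-5-(1,3-dioxolan-2-yl)-3-(triethylsilyl)pent-2-en-1-yl]oxy}diphenylsilane
Conditions: Et3SiH, PtCl2 (5 mol %), XPhos (10 mol %), THF, 50 °C
Reagents that add atoms: triethylsilane CC[SiH](CC)CC
Why: Platinum-catalysed syn-hydrosilylation of an internal propargylic ether, in which the inductive effect and bulk of the CH2OSi group should send silicon to the distal alkyne carbon and the cis addition fixes the E geometry.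

Step 3
Reactants: 5 tert-butyl{[(2E)-5-(1,3-dioxolan-2-yl)-3-(triethylsilyl)pent-2-en-1-yl]oxy}diphenylsilane
Product: 6 (4E)-6-[(tert-butyldiphenylsilyl)oxy]-4-(triethylsilyl)hex-4-enal
Conditions: PPTS, acetone–H2O, 60 °C
Reagents that add atoms: water O
Why: Acid-catalysed acetal hydrolysis under buffered conditions that should leave the vinylsilane and the silyl ether intact.

Step 4
Reactants: 7 (buta-1,3-dien-2-yloxy)trimethylsilane
Product: 9 2-[(2-methoxyethoxy)methoxy]buta-1,3-diene, via lithium dienolate 8 (not isolated)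
Conditions: MeLi, THF, 0 °C; then DMPU, MEMCl, −78 °C → rt
Reagents that add atoms: 2-methoxyethoxymethyl chloride COCCOCCl
Why: Methyllithium cleavage of the silyl enol ether gives the dienolate regiospecifically, and the hard chloromethyl ether should alkylate it on oxygen in the dipolar medium (enolate O-alkylation).

Step 5
Reactants: 9 2-[(2-methoxyethoxy)methoxy]buta-1,3-diene
Product: 10 2-{(2E)-3-[(2-methoxyethoxy)methoxy]but-2-en-1-yl}-4,4,5,5-tetramethyl-1,3,2-dioxaborolane
Conditions: HBpin, Ni(cod)2 (2.5 mol %), PCy3 (2.5 mol %), toluene, rt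
Reagents that add atoms: pinacolborane B1OC(C)(C)C(C)(C)O1
Why: Nickel-catalysed 1,4-hydroboration of a 2-substituted 1,3-diene, in which hydride goes to C1 and boron to C4 of the s-cis-bound diene so that the new methyl group ends cis and the alkoxy group trans to CH2B.

Step 6
Reactants: 10 2-{(2E)-3-[(2-methoxyethoxy)methoxy]but-2-en-1-yl}-4,4,5,5-tetramethyl-1,3,2-dioxaborolane; 6 (4E)-6-[(tert-butyldiphenylsilyl)oxy]-4-(triethylsilyl)hex-4-enal
Product: 13 (2S,3R,6E)-6-{2-[(tert-butyldiphenylsilyl)oxy]ethylidene}-2-ethenyl-2-methyloxepan-3-ol, via borate ester 11 (not isolated), via oxocarbenium ion 12 (not isolated)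
Conditions: (S)-TRIP (5 mol %), 4 Å MS, toluene, −45 → 0 °C; then CH2Cl2, SnCl4 (2.5 equiv), −78 → −20 °C; aq. NaHCO3
Reagents that add atoms: none
Why: The chiral phosphoric acid activates boronate 10 so that its oxygen-bearing γ-carbon adds to the Si face of aldehyde 6 through a closed six-membered chair transition state (bond C2–C3, a catalytic enantioselective γ-alkoxyallylboration), which turns the enol-ether oxygen into a tertiary MEM ether in borate 11. SnCl4 then chelates and ionises the MEM acetal to oxocarbenium ion 12, which is attacked by the silicon-bearing carbon of the tethered vinylsilane, and loss of the triethylsilyl group gives bond C6–C7 and the exocyclic alkene (closest known type: the acetal-initiated, vinylsilane-terminated silyl-Prins cyclisation to alkylidene oxacycles). The oxepane closes in a seven-membered mode that is exo with respect to the vinylsilane double bond and endo with respect to the C=O+ bond (7-exo-trig in the alkene sense). C3 (R) is set by the catalyst through the aldehyde face, and C2 (S) by the fixed alkene geometry of 10 in the chair, where the E-placed alkoxy group ends anti and the Z-placed methyl syn to the new hydroxyl, i.e. methyl cis and vinyl trans to OH on the ring. The E geometry of the ethylidene should follow from ipso substitution of the vinylsilane with retention. The step needs the oxocarbenium ion to be captured by carbon and not by the C3 oxygen, which is secured by keeping that oxygen as an electron-poor pinacol borate and by generating the cation only on the chelating MEM side.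

Step 7
Reactants: 14 3-methylbut-1-yne
Product: 16 (1E)-1-iodo-2,3-dimethylbut-1-ene, via alkenylalane 15 (not isolated)
Conditions: AlMe3, Cp2ZrCl2 (25 mol %), CH2Cl2, rt; then I2, THF, −30 → 0 °C
Reagents that add atoms: trimethylaluminium C[Al](C)C; iodine II
Why: Zirconium-catalysed syn-carboalumination (Negishi carboalumination) places methyl on the internal and aluminium on the terminal carbon, and iodinolysis with retention should give the E-iodide.

Step 8
Reactants: 17 (4S)-4-benzyl-3-propanoyl-1,3-oxazolidin-2-one; 18 3-iodoprop-1-ene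
Product: 20 (4S)-4-benzyl-3-[(2R)-2-methylpent-4-enoyl]-1,3-oxazolidin-2-one, via sodium enolate 19 (not isolated)
Conditions: NaN(SiMe3)2, THF, −78 °C; then 18, −78 → −45 °C
Reagents that add atoms: none
Why: Evans alkylation, in which the chelated Z-enolate is allylated on the face opposite to the benzyl group and thereby sets the (R)-methyl stereocentre.

Step 9
Reactants: 20 (4S)-4-benzyl-3-[(2R)-2-methylpent-4-enoyl]-1,3-oxazolidin-2-one
Product: 21 (2R)-N-methoxy-N,2-dimethylpent-4-enamide
Conditions: MeNH(OMe)·HCl, AlMe3, CH2Cl2, 0 °C → rt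
Reagents that add atoms: N,O-dimethylhydroxylamine hydrochloride CNOC.Cl
Why: Aluminium-amide transamination of the N-acyloxazolidinone (Weinreb amide formation), which removes the auxiliary without touching the α-stereocentre.

Step 10
Reactants: 16 (1E)-1-iodo-2,3-dimethylbut-1-ene; 21 (2R)-N-methoxy-N,2-dimethylpent-4-enamide
Product: 23 (4R,6E)-4,7,8-trimethylnona-1,6-dien-5-one, via alkenyllithium 22 (not isolated)
Conditions: 16, t-BuLi (2 equiv), Et2O, −78 °C; then 21, −78 → 0 °C; 1 M aq. HCl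
Reagents that add atoms: none
Why: Iodine–lithium exchange with retention of alkene geometry followed by Weinreb ketone synthesis, whose chelated tetrahedral intermediate prevents over-addition while the cold acidic quench protects the α-stereocentre.

Step 11
Reactants: 13 (2S,3R,6E)-6-{2-[(tert-butyldiphenylsilyl)oxy]ethylidene}-2-ethenyl-2-methyloxepan-3-ol; 23 (4R,6E)-4,7,8-trimethylnona-1,6-dien-5-one
Product: 24 (3E,6R,8E)-9-[(2S,3R,6E)-6-{2-[(tert-butyldiphenylsilyl)oxy]ethylidene}-3-hydroxy-2-methyloxepan-2-yl]-2,3,6-trimethylnona-3,8-dien-5-one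
Conditions: second-generation Hoveyda–Grubbs catalyst RuCl2(H2IMes)(=CH-C6H4-2-O-i-Pr) (10 mol %), 23 (3 equiv), CH2Cl2, 40 °C
Reagents that add atoms: none
Why: Olefin cross-metathesis between the hindered, non-dimerising vinyl group of 13 and an excess of the unhindered terminal alkene 23, with the trisubstituted enone and ethylidene double bonds expected to be inert.

Step 12
Reactants: 24 (3E,6R,8E)-9-[(2S,3R,6E)-6-{2-[(tert-butyldiphenylsilyl)oxy]ethylidene}-3-hydroxy-2-methyloxepan-2-yl]-2,3,6-trimethylnona-3,8-dien-5-one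
Product: 25 (3E,6R)-9-[(2S,3R,6E)-6-{2-[(tert-butyldiphenylsilyl)oxy]ethylidene}-3-hydroxy-2-methyloxepan-2-yl]-2,3,6-trimethylnon-3-en-5-one
Conditions: H2 (4 atm), RhCl(PPh3)3 (10 mol %), benzene, rt
Reagents that add atoms: none
Why: Homogeneous hydrogenation that discriminates by degree of substitution, so that the 1,2-disubstituted alkene should be saturated while the trisubstituted enone and ethylidene alkenes remain.

Step 13
Reactants: 25 (3E,6R)-9-[(2S,3R,6E)-6-{2-[(tert-butyldiphenylsilyl)oxy]ethylidene}-3-hydroxy-2-methyloxepan-2-yl]-2,3,6-trimethylnon-3-en-5-one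
Product: 26 montanol, (3E,6R)-9-[(2S,3R,6E)-3-hydroxy-6-(2-hydroxyethylidene)-2-methyloxepan-2-yl]-2,3,6-trimethylnon-3-en-5-one
Conditions: Bu4NF, AcOH, THF, 0 °C → rt
Reagents that add atoms: none
Why: Fluoride cleavage of the primary silyl ether, buffered with acetic acid so that the enone and its α-stereocentre are not exposed to base.

**Compound list**

1 | tert-butyl(diphenyl)(prop-2-yn-1-yloxy)silane | C#CCO[Si](c1ccccc1)(c1ccccc1)C(C)(C)C | starting material
2 | 2-(2-bromoethyl)-1,3-dioxolane | BrCCC1OCCO1 | starting material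
3 | {3-[(tert-butyldiphenylsilyl)oxy]prop-1-yn-1-yl}lithium | [Li]C#CCO[Si](c1ccccc1)(c1ccccc1)C(C)(C)C | intermediate
4 | tert-butyl{[5-(1,3-dioxolan-2-yl)pent-2-yn-1-yl]oxy}diphenylsilane | CC(C)(C)[Si](OCC#CCCC1OCCO1)(c1ccccc1)c1ccccc1 | intermediate
5 | tert-butyl{[(2E)-5-(1,3-dioxolan-2-yl)-3-(triethylsilyl)pent-2-en-1-yl]oxy}diphenylsilane | CC[Si](CC)(CC)/C(CCC1OCCO1)=C/CO[Si](c1ccccc1)(c1ccccc1)C(C)(C)C | intermediate
6 | (4E)-6-[(tert-butyldiphenylsilyl)oxy]-4-(triethylsilyl)hex-4-enal | CC[Si](CC)(CC)/C(CCC=O)=C/CO[Si](c1ccccc1)(c1ccccc1)C(C)(C)C | intermediate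
7 | (buta-1,3-dien-2-yloxy)trimethylsilane | C=CC(=C)O[Si](C)(C)C | starting material
8 | lithium buta-1,3-dien-2-olate | [Li+].[O-]C(=C)C=C | intermediate
9 | 2-[(2-methoxyethoxy)methoxy]buta-1,3-diene | C=CC(=C)OCOCCOC | intermediate
10 | 2-{(2E)-3-[(2-methoxyethoxy)methoxy]but-2-en-1-yl}-4,4,5,5-tetramethyl-1,3,2-dioxaborolane | C/C(OCOCCOC)=C\CB1OC(C)(C)C(C)(C)O1 | intermediate
11 | 2-{[(3S,4R,7E)-9-[(tert-butyldiphenylsilyl)oxy]-3-[(2-methoxyethoxy)methoxy]-3-methyl-7-(triethylsilyl)nona-1,7-dien-4-yl]oxy}-4,4,5,5-tetramethyl-1,3,2-dioxaborolane | C=C[C@](C)(OCOCCOC)[C@H](OB1OC(C)(C)C(C)(C)O1)CC/C(=C\CO[Si](c2ccccc2)(c2ccccc2)C(C)(C)C)[Si](CC)(CC)CC | intermediate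
12 | [(3S,4R,7E)-9-[(tert-butyldiphenylsilyl)oxy]-3-methyl-4-[(4,4,5,5-tetramethyl-1,3,2-dioxaborolan-2-yl)oxy]-7-(triethylsilyl)nona-1,7-dien-3-yl](methylidene)oxonium | C=C[C@](C)([O+]=C)[C@H](OB1OC(C)(C)C(C)(C)O1)CC/C(=C\CO[Si](c2ccccc2)(c2ccccc2)C(C)(C)C)[Si](CC)(CC)CC | intermediate
13 | (2S,3R,6E)-6-{2-[(tert-butyldiphenylsilyl)oxy]ethylidene}-2-ethenyl-2-methyloxepan-3-ol | C=C[C@]1(C)OC/C(=C/CO[Si](c2ccccc2)(c2ccccc2)C(C)(C)C)CC[C@H]1O | intermediate
14 | 3-methylbut-1-yne | CC(C)C#C | starting material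
15 | [(1E)-2,3-dimethylbut-1-en-1-yl]dimethylalumane | C[Al](C)/C=C(\C)C(C)C | intermediate
16 | (1E)-1-iodo-2,3-dimethylbut-1-ene | I/C=C(\C)C(C)C | intermediate
17 | (4S)-4-benzyl-3-propanoyl-1,3-oxazolidin-2-one | CCC(=O)N1[C@@H](Cc2ccccc2)COC1=O | starting material
18 | 3-iodoprop-1-ene | C=CCI | starting material
19 | sodium (1Z)-1-[(4S)-4-benzyl-2-oxo-1,3-oxazolidin-3-yl]prop-1-en-1-olate | C/C=C(\[O-])N1[C@@H](Cc2ccccc2)COC1=O.[Na+] | intermediate
20 | (4S)-4-benzyl-3-[(2R)-2-methylpent-4-enoyl]-1,3-oxazolidin-2-one | C=CC[C@@H](C)C(=O)N1[C@@H](Cc2ccccc2)COC1=O | intermediate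
21 | (2R)-N-methoxy-N,2-dimethylpent-4-enamide | C=CC[C@@H](C)C(=O)N(C)OC | intermediate
22 | [(1E)-2,3-dimethylbut-1-en-1-yl]lithium | [Li]/C=C(\C)C(C)C | intermediate
23 | (4R,6E)-4,7,8-trimethylnona-1,6-dien-5-one | C=CC[C@@H](C)C(=O)/C=C(\C)C(C)C | intermediate
24 | (3E,6R,8E)-9-[(2S,3R,6E)-6-{2-[(tert-butyldiphenylsilyl)oxy]ethylidene}-3-hydroxy-2-methyloxepan-2-yl]-2,3,6-trimethylnona-3,8-dien-5-one | C/C(=C\C(=O)[C@H](C)C/C=C/[C@]1(C)OC/C(=C/CO[Si](c2ccccc2)(c2ccccc2)C(C)(C)C)CC[C@H]1O)C(C)C | intermediate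
25 | (3E,6R)-9-[(2S,3R,6E)-6-{2-[(tert-butyldiphenylsilyl)oxy]ethylidene}-3-hydroxy-2-methyloxepan-2-yl]-2,3,6-trimethylnon-3-en-5-one | C/C(=C\C(=O)[C@H](C)CCC[C@]1(C)OC/C(=C/CO[Si](c2ccccc2)(c2ccccc2)C(C)(C)C)CC[C@H]1O)C(C)C | intermediate
26 | montanol, (3E,6R)-9-[(2S,3R,6E)-3-hydroxy-6-(2-hydroxyethylidene)-2-methyloxepan-2-yl]-2,3,6-trimethylnon-3-en-5-one | C/C(=C\C(=O)[C@H](C)CCC[C@]1(C)OC/C(=C/CO)CC[C@H]1O)C(C)C | target

**Totals**

Total step count: 13. Longest linear sequence: 7 steps (steps 1, 2, 3, 6, 11, 12 and 13).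

**Steps most likely to fail**

Step 6 (key step). The oxocarbenium ion may be captured by the neighbouring borate oxygen to give a methylene acetal, after which the ring may close through that oxygen to a tetrahydropyran. A competing uncatalysed allylboration may also erode the enantioselectivity. The fallback sets out from 10 and 6 and returns at 13; it makes the two bonds in separate operations with the C3 oxygen masked as an ester. The allylboration alone ((S)-TRIP, 4 Å MS, toluene, −45 °C, aqueous work-up) should give (3S,4R,7E)-9-[(tert-butyldiphenylsilyl)oxy]-3-[(2-methoxyethoxy)methoxy]-3-methyl-7-(triethylsilyl)nona-1,7-dien-4-ol F1. Acetylation (Ac2O, DMAP, pyridine) should give (3S,4R,7E)-9-[(tert-butyldiphenylsilyl)oxy]-3-[(2-methoxyethoxy)methoxy]-3-methyl-7-(triethylsilyl)nona-1,7-dien-4-yl acetate F2, whose ester oxygen can neither attack nor carry the oxocarbenium ion. The MEM-ether/vinylsilane cyclisation (SnCl4, CH2Cl2, −20 °C) should then give (2S,3R,6E)-6-{2-[(tert-butyldiphenylsilyl)oxy]ethylidene}-2-ethenyl-2-methyloxepan-3-yl acetate F3, and methanolysis (K2CO3, MeOH) should return 13.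

Step 12. The disubstituted alkene sits next to the quaternary ring carbon, and the forcing conditions it may need could also saturate the enone or the ethylidene alkene. The fallback sets out from 13 and 21 and returns at 25; it moves the reduction ahead of enone formation. Cross-metathesis of 13 with amide 21 (same ruthenium catalyst) should give (2R,4E)-5-[(2S,3R,6E)-6-{2-[(tert-butyldiphenylsilyl)oxy]ethylidene}-3-hydroxy-2-methyloxepan-2-yl]-N-methoxy-N,2-dimethylpent-4-enamide F4. Hydrogenation (H2, RhCl(PPh3)3, or excess diimide), now with no enone present, should give (2R)-5-[(2S,3R,6E)-6-{2-[(tert-butyldiphenylsilyl)oxy]ethylidene}-3-hydroxy-2-methyloxepan-2-yl]-N-methoxy-N,2-dimethylpentanamide F5. Addition of an excess of alkenyllithium 22 (from 16, t-BuLi, −78 °C), which first deprotonates the free hydroxyl, should then give 25.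

Step 2. Silicon may be delivered to both alkyne carbons, giving regioisomeric vinylsilanes that would be hard to separate. The fallback sets out from 1 and 2 and returns at 5; it fixes regio- and stereochemistry by hydroalumination and cross-coupling. C-Silylation of 1 (n-BuLi; Et3SiCl) should give tert-butyl(diphenyl){[3-(triethylsilyl)prop-2-yn-1-yl]oxy}silane F6. trans-Hydroalumination at the silicon-bearing carbon (i-Bu2AlH, heptane, 50 °C) and iodinolysis (I2, THF, −78 °C) should give tert-butyl{[(2Z)-3-iodo-3-(triethylsilyl)prop-2-en-1-yl]oxy}diphenylsilane F7. Bromide 2 is converted (Zn, LiCl, THF) into [2-(1,3-dioxolan-2-yl)ethyl]zinc bromide F8, and Negishi coupling of F7 with F8 (PdCl2(dppf), THF, 50 °C), with retention of alkene geometry, should give 5.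

Further compounds
F1 | step 6 | (3S,4R,7E)-9-[(tert-butyldiphenylsilyl)oxy]-3-[(2-methoxyethoxy)methoxy]-3-methyl-7-(triethylsilyl)nona-1,7-dien-4-ol | C=C[C@](C)(OCOCCOC)[C@H](O)CC/C(=C\CO[Si](c1ccccc1)(c1ccccc1)C(C)(C)C)[Si](CC)(CC)CC
F2 | step 6 | (3S,4R,7E)-9-[(tert-butyldiphenylsilyl)oxy]-3-[(2-methoxyethoxy)methoxy]-3-methyl-7-(triethylsilyl)nona-1,7-dien-4-yl acetate | C=C[C@](C)(OCOCCOC)[C@H](OC(C)=O)CC/C(=C\CO[Si](c1ccccc1)(c1ccccc1)C(C)(C)C)[Si](CC)(CC)CC
F3 | step 6 | (2S,3R,6E)-6-{2-[(tert-butyldiphenylsilyl)oxy]ethylidene}-2-ethenyl-2-methyloxepan-3-yl acetate | C=C[C@]1(C)OC/C(=C/CO[Si](c2ccccc2)(c2ccccc2)C(C)(C)C)CC[C@H]1OC(C)=O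
F4 | step 12 | (2R,4E)-5-[(2S,3R,6E)-6-{2-[(tert-butyldiphenylsilyl)oxy]ethylidene}-3-hydroxy-2-methyloxepan-2-yl]-N-methoxy-N,2-dimethylpent-4-enamide | CON(C)C(=O)[C@H](C)C/C=C/[C@]1(C)OC/C(=C/CO[Si](c2ccccc2)(c2ccccc2)C(C)(C)C)CC[C@H]1O
F5 | step 12 | (2R)-5-[(2S,3R,6E)-6-{2-[(tert-butyldiphenylsilyl)oxy]ethylidene}-3-hydroxy-2-methyloxepan-2-yl]-N-methoxy-N,2-dimethylpentanamide | CON(C)C(=O)[C@H](C)CCC[C@]1(C)OC/C(=C/CO[Si](c2ccccc2)(c2ccccc2)C(C)(C)C)CC[C@H]1O
F6 | step 2 | tert-butyl(diphenyl){[3-(triethylsilyl)prop-2-yn-1-yl]oxy}silane | CC[Si](CC)(CC)C#CCO[Si](c1ccccc1)(c1ccccc1)C(C)(C)C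
F7 | step 2 | tert-butyl{[(2Z)-3-iodo-3-(triethylsilyl)prop-2-en-1-yl]oxy}diphenylsilane | CC[Si](CC)(CC)/C(I)=C/CO[Si](c1ccccc1)(c1ccccc1)C(C)(C)C
F8 | step 2 | [2-(1,3-dioxolan-2-yl)ethyl]zinc bromide | Br[Zn]CCC1OCCO1
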